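## Retrosynthetic overview
1. Rings A and B are bought as benzene rings. Ring C (the pyran) is the only ring made. It is closed in the second-to-last step, and the last step removes two MOM groups.
2. Ring C closes at O1–C8a by intramolecular Pd-catalysed C–O coupling of a (2S)-2,3-diarylpropan-1-ol that carries an ortho chloride on ring A.
3. C2 and O1 come from a one-carbon Matteson insertion and oxidation of a secondary benzylic boronic ester. Both operations retain configuration.
4. Key step: an enantioselective three-component conjunctive cross-coupling of ring B aryllithium, vinylB(pin) and ring A aryl bromide. It forms C3–C1' and C4–C4a and sets C3 in one operation, with no isoflavone, hydrogenation or auxiliary.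
5. The ring B bromide comes from syringol (MOM, Br, reverse prenylation, Br). The ring A bromide comes from 4-bromo-3-chlorophenol.

Assumption: in simple aryl/aryl conjunctive couplings the (Sp,Sp)-Mandyphos ligand gives the (R)-1,2-diarylethyl boronic ester, so the (Rp,Rp) antipode is used for (S)-12; if the first run shows the opposite sign, the ligand antipode is swapped.

Shorthand: ArB = 2,4-dimethoxy-3-(methoxymethoxy)-5-(2-methylbut-3-en-2-yl)phenyl. ArA = 2-chloro-4-(methoxymethoxy)phenyl. pin = pinacolato. The target stereocentre is C3 and is (S).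

## Route

Step 1
Reactants: 1 2,6-dimethoxyphenol (syringol)
Product: 2 1,3-dimethoxy-2-(methoxymethoxy)benzene
Conditions: NaH, MOMCl, DMF, 0 °C to rt
Reagents that add atoms: chloromethyl methyl ether (MOMCl), COCCl
Why: Williamson-type O-alkylation gives a MOM acetal that survives organolithiums, Pd couplings and basic peroxide, and masking the OH hands control of later electrophilic substitution to the two OMe groups.

Step 2
Reactants: 2 1,3-dimethoxy-2-(methoxymethoxy)benzene
Product: 3 1-bromo-2,4-dimethoxy-3-(methoxymethoxy)benzene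
Conditions: NBS (1.0 equiv), MeCN, 0 °C to rt, dark
Reagents that add atoms: N-bromosuccinimide (NBS), O=C1CCC(=O)N1Br
Why: Electrophilic aromatic bromination goes ortho to one OMe and para to the other because the flanked central OMOM is twisted out of conjugation, as in 1,2,3-trimethoxybenzene.

Step 3
Reactants: 3 1-bromo-2,4-dimethoxy-3-(methoxymethoxy)benzene; 4 prenylboronic acid pinacol ester
Product: 5 1,3-dimethoxy-2-(methoxymethoxy)-4-(2-methylbut-3-en-2-yl)benzene
Conditions: Pd(OAc)2 (3 mol %), 1,1'-bis(di-tert-butylphosphino)ferrocene (3.6 mol %), K3PO4 aq, THF, 65 °C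
Reagents that add atoms: none
Why: In this γ-selective Suzuki–Miyaura allyl–aryl coupling, SE2' transmetalation places Pd on the tertiary carbon, and the bulky chelating diphosphine blocks the η3-allyl isomerisation and speeds reductive elimination, giving the 1,1-dimethylallyl arene rather than the linear prenyl isomer.

Step 4
Reactants: 5 1,3-dimethoxy-2-(methoxymethoxy)-4-(2-methylbut-3-en-2-yl)benzene
Product: 6 1-bromo-2,4-dimethoxy-3-(methoxymethoxy)-5-(2-methylbut-3-en-2-yl)benzene (ArB-Br)
Conditions: NBS (1.0 equiv), MeCN, 0 °C, dark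
Reagents that add atoms: N-bromosuccinimide (NBS), O=C1CCC(=O)N1Br
Why: Electrophilic aromatic bromination takes the only C–H that is ortho/para to the OMe groups, since the other C–H sits next to the tert-alkyl group and the neopentyl-type monosubstituted alkene is far less nucleophilic than the trialkoxyarene.

Step 5
Reactants: 7 4-bromo-3-chlorophenol
Product: 8 1-bromo-2-chloro-4-(methoxymethoxy)benzene (ArA-Br)
Conditions: NaH, MOMCl, DMF, 0 °C to rt
Reagents that add atoms: chloromethyl methyl ether (MOMCl), COCCl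
Why: This Williamson-type MOM protection gives a ring A partner in which Br marks C4a, Cl marks C8a and the protected oxygen para to Br is the future 7-OH.

Step 6
Reactants: 6 ArB-Br; 9 vinylboronic acid pinacol ester; 8 ArA-Br
Product: 12 (S)-2-[1-(ArB)-2-(ArA)ethyl]-4,4,5,5-tetramethyl-1,3,2-dioxaborolane, via aryllithium ArB-Li 10 (not isolated), via lithium vinylboronate complex 11 (not isolated)
Conditions: n-BuLi (1.0 equiv), THF, −78 °C; 9, −78 °C to rt, evaporate; 8, Pd(OAc)2 (2 mol %), (Rp,Rp)-Mandyphos (P-aryl = 3,5-dimethyl-4-methoxyphenyl, 2.4 mol %), KOTf (2 equiv), THF, 60 °C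
Reagents that add atoms: none
Why: In this enantioselective conjunctive cross-coupling the cationic divalent aryl-palladium formed from 8 (C–Br reacts, C–Cl does not) binds the vinyl group of boronate 11 and triggers a 1,2-metallate shift of ArB from boron to the α-carbon, reductive elimination then forms CH2–ArA, the chiral ligand chooses the alkene face and so sets C3 as (S), and KOTf removes inhibiting bromide as KBr.

Step 7
Reactants: 12 (S)-2-[1-(ArB)-2-(ArA)ethyl]-4,4,5,5-tetramethyl-1,3,2-dioxaborolane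
Product: 15 (2S)-2-(ArB)-3-(ArA)propan-1-ol, via chloromethyl boronate complex 13 (not isolated), via homologated primary boronic ester 14 (not isolated)
Conditions: BrCH2Cl (2.5 equiv), n-BuLi (2.0 equiv), THF, −78 °C to rt; then NaOH aq, H2O2 (30 %), 0 °C to rt
Reagents that add atoms: bromochloromethane, ClCBr; hydrogen peroxide, OO
Why: In this Matteson homologation LiCH2Cl adds to boron and the secondary benzylic carbon migrates with retention while chloride leaves, and the peroxide oxidation acts only on the new primary C–B bond, so C3 stays (S).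

Step 8
Reactants: 15 (2S)-2-(ArB)-3-(ArA)propan-1-ol
Product: 16 (3S)-3-(ArB)-7-(methoxymethoxy)chromane
Conditions: Pd(OAc)2 (5 mol %), 2-(di-tert-butylphosphino)-1,1'-binaphthyl (6 mol %), Cs2CO3, toluene, 80 °C
Reagents that add atoms: none
Why: In this intramolecular Buchwald-type C–O coupling zerovalent palladium inserts into the aryl C–Cl bond and the tethered alkoxide forms a six-membered palladacycle that reductively eliminates faster than β-hydride elimination, without touching the stereocentre or the distant vinyl group.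

Step 9
Reactants: 16 (3S)-3-(ArB)-7-(methoxymethoxy)chromane
Product: 17 (3S)-3-[3-hydroxy-2,4-dimethoxy-5-(2-methylbut-3-en-2-yl)phenyl]chroman-7-ol (target)
Conditions: HCl (cat., about 0.3 M), MeOH, 45 °C
Reagents that add atoms: none
Why: Acid-catalysed transacetalisation removes both MOM groups under conditions too mild to protonate the monosubstituted alkene or cleave the aryl methyl ethers, and there is no free OH ortho to the dimethylallyl group that could cyclise.

## Compound list
1 | 2,6-dimethoxyphenol | COc1cccc(OC)c1O | starting material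
2 | 1,3-dimethoxy-2-(methoxymethoxy)benzene | COCOc1c(OC)cccc1OC | intermediate
3 | 1-bromo-2,4-dimethoxy-3-(methoxymethoxy)benzene | COCOc1c(OC)ccc(Br)c1OC | intermediate
4 | 4,4,5,5-tetramethyl-2-(3-methylbut-2-en-1-yl)-1,3,2-dioxaborolane | CC(C)=CCB1OC(C)(C)C(C)(C)O1 | starting material
5 | 1,3-dimethoxy-2-(methoxymethoxy)-4-(2-methylbut-3-en-2-yl)benzene | C=CC(C)(C)c1ccc(OC)c(OCOC)c1OC | intermediate
6 | 1-bromo-2,4-dimethoxy-3-(methoxymethoxy)-5-(2-methylbut-3-en-2-yl)benzene | C=CC(C)(C)c1cc(Br)c(OC)c(OCOC)c1OC | intermediate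
7 | 4-bromo-3-chlorophenol | Oc1ccc(Br)c(Cl)c1 | starting material
8 | 1-bromo-2-chloro-4-(methoxymethoxy)benzene | COCOc1ccc(Br)c(Cl)c1 | intermediate
9 | 4,4,5,5-tetramethyl-2-vinyl-1,3,2-dioxaborolane | C=CB1OC(C)(C)C(C)(C)O1 | starting material
10 | [2,4-dimethoxy-3-(methoxymethoxy)-5-(2-methylbut-3-en-2-yl)phenyl]lithium | [Li]c1cc(C(C)(C)C=C)c(OC)c(OCOC)c1OC | intermediate
11 | lithium (ArB)(vinyl)(pinacolato)borate | [Li+].C=C[B-]1(OC(C)(C)C(C)(C)O1)c1cc(C(C)(C)C=C)c(OC)c(OCOC)c1OC | intermediate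
12 | (S)-2-[1-(ArB)-2-(ArA)ethyl]-4,4,5,5-tetramethyl-1,3,2-dioxaborolane | C=CC(C)(C)c1cc([C@@H](B2OC(C)(C)C(C)(C)O2)Cc2ccc(OCOC)cc2Cl)c(OC)c(OCOC)c1OC | intermediate
13 | lithium (chloromethyl)[(S)-1-(ArB)-2-(ArA)ethyl](pinacolato)borate | [Li+].C=CC(C)(C)c1cc([C@@H]([B-]2(CCl)OC(C)(C)C(C)(C)O2)Cc2ccc(OCOC)cc2Cl)c(OC)c(OCOC)c1OC | intermediate
14 | (S)-2-[2-(ArB)-3-(ArA)propyl]-4,4,5,5-tetramethyl-1,3,2-dioxaborolane | C=CC(C)(C)c1cc([C@@H](CB2OC(C)(C)C(C)(C)O2)Cc2ccc(OCOC)cc2Cl)c(OC)c(OCOC)c1OC | intermediate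
15 | (2S)-2-(ArB)-3-(ArA)propan-1-ol | C=CC(C)(C)c1cc([C@@H](CO)Cc2ccc(OCOC)cc2Cl)c(OC)c(OCOC)c1OC | intermediate
16 | (3S)-3-(ArB)-7-(methoxymethoxy)chromane | C=CC(C)(C)c1cc([C@H]2COc3cc(OCOC)ccc3C2)c(OC)c(OCOC)c1OC | intermediate
17 | (3S)-3-[3-hydroxy-2,4-dimethoxy-5-(2-methylbut-3-en-2-yl)phenyl]chroman-7-ol | C=CC(C)(C)c1cc([C@H]2COc3cc(O)ccc3C2)c(OC)c(O)c1OC | target

## Totals and risks
Total step count: 9. Longest linear sequence: 8 (steps 1, 2, 3, 4, 6, 7, 8, 9).

**Step 6 (highest risk).**
- Risk: both aryl partners are ortho-substituted. Direct biaryl Suzuki transfer from 11, or Heck insertion at the dimethylallyl vinyl group, could compete with the metallate shift.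
- The fallback sets out from 6 and 8 and comes back at 15. It replaces catalysis with auxiliary-controlled enolate alkylation.
- Ring B side: Negishi-type coupling of 6 with BrZnCH2CO2Et (Pd(dba)2, QPhos, THF, rt) gives ethyl 2-(ArB)acetate F3. LiOH in THF/water gives 2-(ArB)acetic acid F4. DCC/DMAP coupling with (S)-4-benzyloxazolidin-2-one gives (4S)-4-benzyl-3-[2-(ArB)acetyl]oxazolidin-2-one F5.
- Ring A side: bromine–magnesium exchange on 8 and formylation (i-PrMgCl·LiCl, −15 °C, then DMF) gives 2-chloro-4-(methoxymethoxy)benzaldehyde F6. NaBH4 gives [2-chloro-4-(methoxymethoxy)phenyl]methanol F7. CBr4/PPh3 gives 1-(bromomethyl)-2-chloro-4-(methoxymethoxy)benzene F8.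
- Union: Evans alkylation of F5 with F8 (NaHMDS, THF, −78 °C) occurs on the face away from the benzyl group. It gives (4S)-4-benzyl-3-[(2S)-2-(ArB)-3-(ArA)propanoyl]oxazolidin-2-one F9, and LiBH4 in Et2O/MeOH releases 15.

**Step 3.**
- Risk: making a quaternary carbon next to an ortho OMe may erode the γ/α ratio or stall the coupling.
- The fallback sets out from 3 and comes back at 5. It builds the quaternary carbon by enolate-type arylation, so no allyl regiochemistry question arises.
- α-Arylation of isobutyronitrile (Pd(OAc)2, rac-BINAP, NaHMDS, toluene, 100 °C) gives 2-[2,4-dimethoxy-3-(methoxymethoxy)phenyl]-2-methylpropanenitrile F1.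
- DIBAL-H (toluene, −78 °C, mild aqueous citric acid work-up) gives 2-[2,4-dimethoxy-3-(methoxymethoxy)phenyl]-2-methylpropanal F2.
- Wittig methylenation (Ph3PCH3Br, KOt-Bu, THF) gives 5.

**Step 8.**
- Risk: the aryl chloride is electron-rich and the alcohol is primary, so β-hydride elimination to the aldehyde and the dechlorinated arene can win.
- The fallback sets out from 15 and comes back at 16. It forms the O1–C2 bond by SN2 at the primary carbon instead of O1–C8a at palladium.
- Miyaura borylation of the chloride (B2pin2, Pd(OAc)2, XPhos, KOAc, dioxane, 90 °C) gives (2S)-2-(ArB)-3-[4-(methoxymethoxy)-2-(pinacolatoboryl)phenyl]propan-1-ol F10.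
- NaOH/H2O2 gives (2S)-2-(ArB)-3-[2-hydroxy-4-(methoxymethoxy)phenyl]propan-1-ol F11.
- Mitsunobu cyclisation of its single free phenol (PPh3, DIAD, THF, 0 °C) gives 16.

## Further compounds
F1 | step 3 | 2-[2,4-dimethoxy-3-(methoxymethoxy)phenyl]-2-methylpropanenitrile | N#CC(C)(C)c1ccc(OC)c(OCOC)c1OC
F2 | step 3 | 2-[2,4-dimethoxy-3-(methoxymethoxy)phenyl]-2-methylpropanal | O=CC(C)(C)c1ccc(OC)c(OCOC)c1OC
F3 | step 6 | ethyl 2-(ArB)acetate | CCOC(=O)Cc1cc(C(C)(C)C=C)c(OC)c(OCOC)c1OC
F4 | step 6 | 2-(ArB)acetic acid | OC(=O)Cc1cc(C(C)(C)C=C)c(OC)c(OCOC)c1OC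
F5 | step 6 | (4S)-4-benzyl-3-[2-(ArB)acetyl]oxazolidin-2-one | O=C1OC[C@H](Cc2ccccc2)N1C(=O)Cc1cc(C(C)(C)C=C)c(OC)c(OCOC)c1OC
F6 | step 6 | 2-chloro-4-(methoxymethoxy)benzaldehyde | COCOc1ccc(C=O)c(Cl)c1
F7 | step 6 | [2-chloro-4-(methoxymethoxy)phenyl]methanol | COCOc1ccc(CO)c(Cl)c1
F8 | step 6 | 1-(bromomethyl)-2-chloro-4-(methoxymethoxy)benzene | COCOc1ccc(CBr)c(Cl)c1
F9 | step 6 | (4S)-4-benzyl-3-[(2S)-2-(ArB)-3-(ArA)propanoyl]oxazolidin-2-one | O=C1OC[C@H](Cc2ccccc2)N1C(=O)[C@@H](Cc1ccc(OCOC)cc1Cl)c1cc(C(C)(C)C=C)c(OC)c(OCOC)c1OC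
F10 | step 8 | (2S)-2-(ArB)-3-[4-(methoxymethoxy)-2-(pinacolatoboryl)phenyl]propan-1-ol | C=CC(C)(C)c1cc([C@@H](CO)Cc2ccc(OCOC)cc2B3OC(C)(C)C(C)(C)O3)c(OC)c(OCOC)c1OC
F11 | step 8 | (2S)-2-(ArB)-3-[2-hydroxy-4-(methoxymethoxy)phenyl]propan-1-ol | C=CC(C)(C)c1cc([C@@H](CO)Cc2ccc(OCOC)cc2O)c(OC)c(OCOC)c1OC
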